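**Plan**

Numbering is that of an octahydroazulene: ring A (five-membered) is C1, C2, C3, C3a, C8a; ring B (seven-membered) is C3a, C4–C8, C8a. C3 carries OH and isopropyl, C4 the vanillate, C6 and C8a the methyl groups, C7 the free OH.

- Cuts, in order: the ester C4–O; the ring B alkene C5=C6 (metathesis); the C3–isopropyl bond; then C2–C3 and C3a–C8a of ring A in one retro-step; last the enol ether C–O bond.
- Enabling feature: in ring A the carbinol carbon C3 lies between the CH2 C2 and the ring-fusion CH C3a, which is bonded to the quaternary C8a. C3(=O)–C3a–C8a(CH3)–C1H2–C2H2 is the cyclopentanone that a pent-4-enal gives by hydroacylation, and that aldehyde (formyl C3, vinyl C1=C2 on C8a) is the Claisen product of an (E,E)-allyl vinyl ether in which the C3 oxygen bridges C3 and C2.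
- Forward: fragment 1 (allylic alcohol, C2–C1–C8a–C8–C7–C6) and fragment 2 (vinyl iodide, C3–C3a–C4–C5) are joined as an ether; tandem Claisen rearrangement/hydroacylation builds ring A; isopropyl addition; metathesis closes ring B; esterification with fragment 3.
- Stereochemistry: C7 and C4 come from two Sharpless kinetic resolutions; C3a and C8a from the chair Claisen transition state (E,E geometry for the relative, the C4 silyloxy centre for the absolute sense); C3 from addition to the ketone anti to the C3a side chain and the C8a methyl.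

Key step: step 10

Remark: the (S)-silyloxy centre at C4 is assumed to steer the Claisen stage in the inside-alkoxy sense (allyl terminus anti to the propenyl group); crotonaldehyde is used as its (E)-isomer.

**Route**

Step 1
Reactants: 1 methacrolein; 2 propargyl bromide
Product: 3 rac-2-methylhex-1-en-5-yn-3-ol
Conditions: Zn dust, THF/sat. aq NH4Cl, 0 °C to rt
Reagents that add atoms: none
Why: Barbier-type propargylation, in which the organozinc species formed in situ adds 1,2 to the enal to give the racemic homopropargylic alcohol that step 2 resolves.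

Step 2
Reactants: 3 rac-2-methylhex-1-en-5-yn-3-ol
Product: 4 (R)-2-methylhex-1-en-5-yn-3-ol
Conditions: Ti(OiPr)4 (0.2 equiv), L-(+)-DIPT (0.24 equiv), t-BuOOH (0.6 equiv), 4 Å MS, CH2Cl2, −20 °C; stopped near 55–60 % conversion, unreacted alcohol recovered
Reagents that add atoms: none
Why: Sharpless kinetic resolution of a secondary allylic alcohol, in which L-(+)-tartrate epoxidises the (S)-enantiomer fast, so the unreacted (R)-alcohol with the C7 configuration should be recovered in high ee.

Step 3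
Reactants: 4 (R)-2-methylhex-1-en-5-yn-3-ol
Product: 5 (R)-tert-butyldimethyl[(2-methylhex-1-en-5-yn-3-yl)oxy]silane
Conditions: TBSCl, imidazole, DMF, rt
Reagents that add atoms: tert-butyldimethylsilyl chloride CC(C)(C)[Si](C)(C)Cl
Why: Imidazole-promoted silylation protects the C7 hydroxyl for the aluminium, copper, rhodium and cerium steps without touching the stereocentre.

Step 4
Reactants: 5 (R)-tert-butyldimethyl[(2-methylhex-1-en-5-yn-3-yl)oxy]silane
Product: 7 (2E,5R)-5-(tert-butyldimethylsilyloxy)-3,6-dimethylhepta-2,6-dien-1-ol, via alkenyldimethylalane 6 (not isolated)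
Conditions: Me3Al (3 equiv), Cp2ZrCl2 (0.25 equiv), CH2Cl2, 0 °C to rt; then n-BuLi, (CH2O)n, THF, −78 °C to rt
Reagents that add atoms: trimethylaluminium C[Al](C)C; paraformaldehyde (as formaldehyde) C=O
Why: Zirconium-catalysed syn-carboalumination of the terminal alkyne (Negishi carboalumination) puts CH3 on the internal and aluminium on the terminal carbon, and hydroxymethylation of the derived alanate proceeds with retention, so the (E)-trisubstituted allylic alcohol should form while the 1,1-disubstituted alkene and the silyl ether stay intact.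

Step 5
Reactants: 8 (E)-crotonaldehyde; 9 ethynylmagnesium bromide
Product: 10 rac-(E)-hex-4-en-1-yn-3-ol
Conditions: THF, −20 °C to 0 °C; aq NH4Cl
Reagents that add atoms: none
Why: 1,2-Addition of the alkynyl Grignard reagent to the enal gives the racemic enynol.

Step 6
Reactants: 10 rac-(E)-hex-4-en-1-yn-3-ol
Product: 11 (3S,4E)-hex-4-en-1-yn-3-ol
Conditions: Ti(OiPr)4 (0.2 equiv), L-(+)-DIPT (0.24 equiv), t-BuOOH (0.6 equiv), 4 Å MS, CH2Cl2, −20 °C; stopped near 55–60 % conversion, unreacted alcohol recovered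
Reagents that add atoms: none
Why: Sharpless kinetic resolution, in which L-(+)-tartrate epoxidises the propenyl group of the (R)-enantiomer fast (same spatial sense as in step 2, the descriptor differing because ethynyl outranks propenyl), leaving the (S)-alcohol with the C4 configuration.

Step 7
Reactants: 11 (3S,4E)-hex-4-en-1-yn-3-ol
Product: 12 triethyl{[(3S,4E)-hex-4-en-1-yn-3-yl]oxy}silane
Conditions: TESCl, imidazole, DMF, 0 °C to rt
Reagents that add atoms: triethylsilyl chloride CC[Si](CC)(CC)Cl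
Why: Silylation gives a C4 silyl ether that can later be removed in the presence of the C7 TBS ether; the stereocentre is not touched.

Step 8
Reactants: 12 triethyl{[(3S,4E)-hex-4-en-1-yn-3-yl]oxy}silane
Product: 14 triethyl{[(1E,3S,4E)-1-iodohexa-1,4-dien-3-yl]oxy}silane, via alkenylzirconocene chloride 13 (not isolated)
Conditions: Cp2Zr(H)Cl (1.2 equiv), THF, rt; then I2, 0 °C
Reagents that add atoms: iodine II
Why: Hydrozirconation–iodination, in which syn-addition of Zr–H places zirconium on the terminal alkyne carbon and iodinolysis with retention gives the (E)-vinyl iodide, the 1,2-disubstituted alkene reacting far more slowly with Cp2Zr(H)Cl.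

Step 9
Reactants: 7 (2E,5R)-5-(tert-butyldimethylsilyloxy)-3,6-dimethylhepta-2,6-dien-1-ol; 14 triethyl{[(1E,3S,4E)-1-iodohexa-1,4-dien-3-yl]oxy}silane
Product: 15 tert-butyl{[(3R,5E)-2,5-dimethyl-7-{[(1E,3S,4E)-3-(triethylsilyloxy)hexa-1,4-dien-1-yl]oxy}hepta-1,5-dien-3-yl]oxy}dimethylsilane
Conditions: CuI (10 mol %), 3,4,7,8-tetramethyl-1,10-phenanthroline (20 mol %), Cs2CO3, toluene, 80 °C
Reagents that add atoms: none
Why: Copper-catalysed C–O cross-coupling (Ullmann-type vinylation of the primary allylic alcohol) proceeds with retention of the (E)-vinyl geometry and below the temperature of the Claisen rearrangement, which should give the (E,E)-allyl vinyl ether.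

Step 10
Reactants: 15 tert-butyl{[(3R,5E)-2,5-dimethyl-7-{[(1E,3S,4E)-3-(triethylsilyloxy)hexa-1,4-dien-1-yl]oxy}hepta-1,5-dien-3-yl]oxy}dimethylsilane
Product: 17 (2S,3R)-3-[(2R)-2-(tert-butyldimethylsilyloxy)-3-methylbut-3-en-1-yl]-3-methyl-2-[(1S,2E)-1-(triethylsilyloxy)but-2-en-1-yl]cyclopentan-1-one, via pent-4-enal 16 (not isolated)
Conditions: [Rh(cod)Cl]2 (5 mol %), dppe (10 mol %), PhCN, 130 °C, sealed tube
Reagents that add atoms: none
Why: Heating takes the allyl vinyl ether through a chair Claisen transition state to the γ,δ-unsaturated aldehyde 16 (new C3a–C8a bond between the enol-ether β-carbon and the methyl-bearing allyl terminus), after which the monovalent rhodium catalyst adds the aldehyde C–H oxidatively, inserts the new terminal vinyl group into Rh–H and reductively eliminates the C3–C2 bond; the closest known reaction type is the tandem Claisen rearrangement/intramolecular hydroacylation of allyl vinyl ethers to cyclopentanones. Ring A is the only ring closed, by endo hydroacylation of the pent-4-enal (acyl carbon to the terminal alkene carbon through a six-membered acylrhodium metallacycle). The relative configuration of the two new stereocentres C3a and C8a follows from the chair transition state with the (E)-enol ether and the (E)-trisubstituted allyl unit, which puts the silyloxybutenyl group on C3a and the CH2 arm on C8a syn in the open chain, that is the side chain cis to the C8a methyl on ring A. The absolute sense is set by the (S)-silyloxy centre next to the enol ether, the allyl terminus adding to the face opposite the propenyl group with the C–O bond in the inside position. The step needs site selectivity in the hydroacylation, which the substitution pattern should secure: the monosubstituted vinyl group on the quaternary carbon inserts in preference to the 1,2-disubstituted propenyl and the 1,1-disubstituted isopropenyl groups, and no stereocentre is touched after the sigmatropic stage.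

Step 11
Reactants: 17 (2S,3R)-3-[(2R)-2-(tert-butyldimethylsilyloxy)-3-methylbut-3-en-1-yl]-3-methyl-2-[(1S,2E)-1-(triethylsilyloxy)but-2-en-1-yl]cyclopentan-1-one
Product: 18 (1R,2S,3R)-3-[(2R)-2-(tert-butyldimethylsilyloxy)-3-methylbut-3-en-1-yl]-3-methyl-1-(propan-2-yl)-2-[(1S,2E)-1-(triethylsilyloxy)but-2-en-1-yl]cyclopentan-1-ol
Conditions: i-PrMgCl, CeCl3, THF, −78 °C to 0 °C
Reagents that add atoms: isopropylmagnesium chloride CC(C)[Mg]Cl
Why: Organocerium 1,2-addition, in which the weakly basic reagent should suppress enolisation (with loss of silyloxide) and β-hydride reduction, and attack from the face opposite the adjacent silyloxybutenyl chain and the methyl on the quaternary carbon sets C3 with OH cis to both.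

Step 12
Reactants: 18 (1R,2S,3R)-3-[(2R)-2-(tert-butyldimethylsilyloxy)-3-methylbut-3-en-1-yl]-3-methyl-1-(propan-2-yl)-2-[(1S,2E)-1-(triethylsilyloxy)but-2-en-1-yl]cyclopentan-1-ol
Product: 19 (3R,3aS,4S,7R,8aR)-7-(tert-butyldimethylsilyloxy)-6,8a-dimethyl-3-(propan-2-yl)-4-(triethylsilyloxy)-1,2,3,3a,4,7,8,8a-octahydroazulen-3-ol
Conditions: second-generation Grubbs catalyst RuCl2(=CHPh)(PCy3)(SIMes) (10 mol %), toluene, 80 °C, high dilution
Reagents that add atoms: none
Why: Ring-closing metathesis of the propenyl and isopropenyl groups with loss of propene closes ring B as its trisubstituted C5=C6 alkene, the ring enforcing the Z geometry and no stereocentre being touched.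

Step 13
Reactants: 19 (3R,3aS,4S,7R,8aR)-7-(tert-butyldimethylsilyloxy)-6,8a-dimethyl-3-(propan-2-yl)-4-(triethylsilyloxy)-1,2,3,3a,4,7,8,8a-octahydroazulen-3-ol
Product: 20 (3R,3aS,4S,7R,8aR)-7-(tert-butyldimethylsilyloxy)-6,8a-dimethyl-3-(propan-2-yl)-1,2,3,3a,4,7,8,8a-octahydroazulene-3,4-diol
Conditions: PPTS (cat.), MeOH, 0 °C to rt
Reagents that add atoms: none
Why: Acid-catalysed methanolysis removes the triethylsilyl ether selectively, the bulkier tert-butyldimethylsilyl ether at C7 being much slower to cleave.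

Step 14
Reactants: 21 vanillic acid
Product: 23 4-(tert-butyldimethylsilyloxy)-3-methoxybenzoic acid, via silyl ester 22 (not isolated)
Conditions: TBSCl (2.2 equiv), imidazole, DMF, rt; then AcOH, THF/H2O, rt
Reagents that add atoms: tert-butyldimethylsilyl chloride CC(C)(C)[Si](C)(C)Cl
Why: Silylation of phenol and acid followed by mild hydrolysis of the labile silyl ester leaves the phenol protected for the esterification.

Step 15
Reactants: 20 (3R,3aS,4S,7R,8aR)-7-(tert-butyldimethylsilyloxy)-6,8a-dimethyl-3-(propan-2-yl)-1,2,3,3a,4,7,8,8a-octahydroazulene-3,4-diol; 23 4-(tert-butyldimethylsilyloxy)-3-methoxybenzoic acid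
Product: 24 (3R,3aS,4S,7R,8aR)-7-(tert-butyldimethylsilyloxy)-3-hydroxy-6,8a-dimethyl-3-(propan-2-yl)-1,2,3,3a,4,7,8,8a-octahydroazulen-4-yl 4-(tert-butyldimethylsilyloxy)-3-methoxybenzoate
Conditions: DCC, DMAP, CH2Cl2, rt
Reagents that add atoms: none
Why: Steglich esterification (carbodiimide activation, acyl transfer by DMAP) acylates the secondary C4 alcohol with retention, the tertiary C3 alcohol being too hindered to react.

Step 16
Reactants: 24 (3R,3aS,4S,7R,8aR)-7-(tert-butyldimethylsilyloxy)-3-hydroxy-6,8a-dimethyl-3-(propan-2-yl)-1,2,3,3a,4,7,8,8a-octahydroazulen-4-yl 4-(tert-butyldimethylsilyloxy)-3-methoxybenzoate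
Product: 25 (3R,3aS,4S,7R,8aR)-3,7-dihydroxy-6,8a-dimethyl-3-(propan-2-yl)-1,2,3,3a,4,7,8,8a-octahydroazulen-4-yl 4-hydroxy-3-methoxybenzoate
Conditions: HF·pyridine, pyridine/THF, 0 °C to rt
Reagents that add atoms: none
Why: Fluoride-mediated desilylation cleaves the aryl and the secondary silyl ether without touching the ester, which should give the target.

**Compound list**

1 | methacrolein | CC(=C)C=O | starting material
2 | propargyl bromide | BrCC#C | starting material
3 | rac-2-methylhex-1-en-5-yn-3-ol | C=C(C)C(O)CC#C | intermediate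
4 | (R)-2-methylhex-1-en-5-yn-3-ol | C=C(C)[C@H](O)CC#C | intermediate
5 | (R)-tert-butyldimethyl[(2-methylhex-1-en-5-yn-3-yl)oxy]silane | C=C(C)[C@H](O[Si](C)(C)C(C)(C)C)CC#C | intermediate
6 | dimethyl[(1E,4R)-4-(tert-butyldimethylsilyloxy)-2,5-dimethylhexa-1,5-dien-1-yl]alane | C=C(C)[C@H](O[Si](C)(C)C(C)(C)C)C/C(C)=C/[Al](C)C | intermediate
7 | (2E,5R)-5-(tert-butyldimethylsilyloxy)-3,6-dimethylhepta-2,6-dien-1-ol | C=C(C)[C@H](O[Si](C)(C)C(C)(C)C)C/C(C)=C/CO | intermediate
8 | (E)-crotonaldehyde | C/C=C/C=O | starting material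
9 | ethynylmagnesium bromide | C#C[Mg]Br | starting material
10 | rac-(E)-hex-4-en-1-yn-3-ol | C/C=C/C(O)C#C | intermediate
11 | (3S,4E)-hex-4-en-1-yn-3-ol | C/C=C/[C@H](O)C#C | intermediate
12 | triethyl{[(3S,4E)-hex-4-en-1-yn-3-yl]oxy}silane | C/C=C/[C@H](O[Si](CC)(CC)CC)C#C | intermediate
13 | chlorobis(cyclopentadienyl)[(1E,3S,4E)-3-(triethylsilyloxy)hexa-1,4-dien-1-yl]zirconium | C/C=C/[C@H](O[Si](CC)(CC)CC)/C=C/[Zr](Cl)(C1C=CC=C1)C1C=CC=C1 | intermediate
14 | triethyl{[(1E,3S,4E)-1-iodohexa-1,4-dien-3-yl]oxy}silane | C/C=C/[C@H](O[Si](CC)(CC)CC)/C=C/I | intermediate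
15 | tert-butyl{[(3R,5E)-2,5-dimethyl-7-{[(1E,3S,4E)-3-(triethylsilyloxy)hexa-1,4-dien-1-yl]oxy}hepta-1,5-dien-3-yl]oxy}dimethylsilane | C/C=C/[C@H](O[Si](CC)(CC)CC)/C=C/OC/C=C(C)/C[C@@H](O[Si](C)(C)C(C)(C)C)C(C)=C | intermediate
16 | (2S,3S)-3-[(2R)-2-(tert-butyldimethylsilyloxy)-3-methylbut-3-en-1-yl]-3-methyl-2-[(1S,2E)-1-(triethylsilyloxy)but-2-en-1-yl]pent-4-enal | C/C=C/[C@H](O[Si](CC)(CC)CC)[C@@H](C=O)[C@](C)(C=C)C[C@@H](O[Si](C)(C)C(C)(C)C)C(C)=C | intermediate
17 | (2S,3R)-3-[(2R)-2-(tert-butyldimethylsilyloxy)-3-methylbut-3-en-1-yl]-3-methyl-2-[(1S,2E)-1-(triethylsilyloxy)but-2-en-1-yl]cyclopentan-1-one | C/C=C/[C@H](O[Si](CC)(CC)CC)[C@H]1C(=O)CC[C@]1(C)C[C@@H](O[Si](C)(C)C(C)(C)C)C(C)=C | intermediate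
18 | (1R,2S,3R)-3-[(2R)-2-(tert-butyldimethylsilyloxy)-3-methylbut-3-en-1-yl]-3-methyl-1-(propan-2-yl)-2-[(1S,2E)-1-(triethylsilyloxy)but-2-en-1-yl]cyclopentan-1-ol | C/C=C/[C@H](O[Si](CC)(CC)CC)[C@H]1[C@](O)(C(C)C)CC[C@]1(C)C[C@@H](O[Si](C)(C)C(C)(C)C)C(C)=C | intermediate
19 | (3R,3aS,4S,7R,8aR)-7-(tert-butyldimethylsilyloxy)-6,8a-dimethyl-3-(propan-2-yl)-4-(triethylsilyloxy)-1,2,3,3a,4,7,8,8a-octahydroazulen-3-ol | CC[Si](CC)(CC)O[C@H]1C=C(C)[C@H](O[Si](C)(C)C(C)(C)C)C[C@@]2(C)CC[C@@](O)(C(C)C)[C@H]12 | intermediate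
20 | (3R,3aS,4S,7R,8aR)-7-(tert-butyldimethylsilyloxy)-6,8a-dimethyl-3-(propan-2-yl)-1,2,3,3a,4,7,8,8a-octahydroazulene-3,4-diol | O[C@H]1C=C(C)[C@H](O[Si](C)(C)C(C)(C)C)C[C@@]2(C)CC[C@@](O)(C(C)C)[C@H]12 | intermediate
21 | vanillic acid | COc1cc(C(=O)O)ccc1O | starting material
22 | tert-butyldimethylsilyl 4-(tert-butyldimethylsilyloxy)-3-methoxybenzoate | COc1cc(C(=O)O[Si](C)(C)C(C)(C)C)ccc1O[Si](C)(C)C(C)(C)C | intermediate
23 | 4-(tert-butyldimethylsilyloxy)-3-methoxybenzoic acid | COc1cc(C(=O)O)ccc1O[Si](C)(C)C(C)(C)C | intermediate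
24 | (3R,3aS,4S,7R,8aR)-7-(tert-butyldimethylsilyloxy)-3-hydroxy-6,8a-dimethyl-3-(propan-2-yl)-1,2,3,3a,4,7,8,8a-octahydroazulen-4-yl 4-(tert-butyldimethylsilyloxy)-3-methoxybenzoate | COc1cc(C(=O)O[C@H]2C=C(C)[C@H](O[Si](C)(C)C(C)(C)C)C[C@@]3(C)CC[C@@](O)(C(C)C)[C@H]23)ccc1O[Si](C)(C)C(C)(C)C | intermediate
25 | (3R,3aS,4S,7R,8aR)-3,7-dihydroxy-6,8a-dimethyl-3-(propan-2-yl)-1,2,3,3a,4,7,8,8a-octahydroazulen-4-yl 4-hydroxy-3-methoxybenzoate | COc1cc(C(=O)O[C@H]2C=C(C)[C@H](O)C[C@@]3(C)CC[C@@](O)(C(C)C)[C@H]23)ccc1O | target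

**Totals and risks**

Total step count: 16. Longest linear sequence: 11 steps (steps 1–4, 9–13, 15, 16).

Risk 1, step 10. In the sigmatropic stage the silyloxy-bearing centre may deliver the allyl terminus to the other face of the enol ether, so that C3a and C8a form with the wrong sense relative to C4 and C7. The fallback sets out from 10 and comes back at 24. Kinetic resolution of 10 with D-(−)-DIPT leaves the enantiomeric alcohol (3R,4E)-hex-4-en-1-yn-3-ol F1. Silylation gives the TES ether F2, hydrozirconation gives the alkenylzirconocene chloride F3 and iodinolysis gives the vinyl iodide F4. Copper-catalysed coupling with 7 gives the C4-epimeric allyl vinyl ether F5, which under the step 10 conditions passes through the pent-4-enal F6 to the cyclopentanone F7, now with the required C3a and C8a configuration. Isopropylcerium addition gives the carbinol F8, metathesis gives the hydroazulene F9 and TES removal gives the C4-epimeric diol F10. Mitsunobu esterification of F10 with 23 (PPh3, DIAD, toluene, 0 °C) inverts C4 and gives 24.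

Risk 2, step 12. Ring closure to the trans-fused cycloheptene may be slow because both alkenes are hindered (a 1,1-disubstituted partner and two allylic silyl ethers), so that catalyst decay, alkene isomerisation or oligomerisation takes over. The fallback sets out from 18 and comes back at 20. The TES group is removed first (PPTS, MeOH) to give the free allylic alcohol, the diol F11. A free allylic hydroxyl speeds up loading of the ruthenium carbene on the propenyl group (hydroxyl-assisted metathesis), and ring closure of F11 under the step 12 conditions leads directly to 20.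

Risk 3, step 11. Enolisation of the hindered ketone toward the silyloxy-bearing side chain (with loss of silyloxide) or β-hydride transfer from the isopropyl reagent may compete with addition. The fallback sets out from 17 and comes back at 19. Ring B is closed first by metathesis of 17 under the step 12 conditions to give the hydroazulenone F12. Isopropenylmagnesium bromide with CeCl3, a less basic sp2 nucleophile that is not prone to hydride transfer, adds from the face opposite the angular methyl group to give the carbinol F13. Hydrogenation of the 1,1-disubstituted alkene with RhCl(PPh3)3 and H2 (the ring alkene is trisubstituted and flanked by two silyl ethers) gives 19.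

Further compounds
F1 | step 10 | (3R,4E)-hex-4-en-1-yn-3-ol | C/C=C/[C@@H](O)C#C
F2 | step 10 | triethyl{[(3R,4E)-hex-4-en-1-yn-3-yl]oxy}silane | C/C=C/[C@@H](O[Si](CC)(CC)CC)C#C
F3 | step 10 | chlorobis(cyclopentadienyl)[(1E,3R,4E)-3-(triethylsilyloxy)hexa-1,4-dien-1-yl]zirconium | C/C=C/[C@@H](O[Si](CC)(CC)CC)/C=C/[Zr](Cl)(C1C=CC=C1)C1C=CC=C1
F4 | step 10 | triethyl{[(1E,3R,4E)-1-iodohexa-1,4-dien-3-yl]oxy}silane | C/C=C/[C@@H](O[Si](CC)(CC)CC)/C=C/I
F5 | step 10 | tert-butyl{[(3R,5E)-2,5-dimethyl-7-{[(1E,3R,4E)-3-(triethylsilyloxy)hexa-1,4-dien-1-yl]oxy}hepta-1,5-dien-3-yl]oxy}dimethylsilane | C/C=C/[C@@H](O[Si](CC)(CC)CC)/C=C/OC/C=C(C)/C[C@@H](O[Si](C)(C)C(C)(C)C)C(C)=C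
F6 | step 10 | (2S,3S)-3-[(2R)-2-(tert-butyldimethylsilyloxy)-3-methylbut-3-en-1-yl]-3-methyl-2-[(1R,2E)-1-(triethylsilyloxy)but-2-en-1-yl]pent-4-enal | C/C=C/[C@@H](O[Si](CC)(CC)CC)[C@@H](C=O)[C@](C)(C=C)C[C@@H](O[Si](C)(C)C(C)(C)C)C(C)=C
F7 | step 10 | (2S,3R)-3-[(2R)-2-(tert-butyldimethylsilyloxy)-3-methylbut-3-en-1-yl]-3-methyl-2-[(1R,2E)-1-(triethylsilyloxy)but-2-en-1-yl]cyclopentan-1-one | C/C=C/[C@@H](O[Si](CC)(CC)CC)[C@H]1C(=O)CC[C@]1(C)C[C@@H](O[Si](C)(C)C(C)(C)C)C(C)=C
F8 | step 10 | (1R,2S,3R)-3-[(2R)-2-(tert-butyldimethylsilyloxy)-3-methylbut-3-en-1-yl]-3-methyl-1-(propan-2-yl)-2-[(1R,2E)-1-(triethylsilyloxy)but-2-en-1-yl]cyclopentan-1-ol | C/C=C/[C@@H](O[Si](CC)(CC)CC)[C@H]1[C@](O)(C(C)C)CC[C@]1(C)C[C@@H](O[Si](C)(C)C(C)(C)C)C(C)=C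
F9 | step 10 | (3R,3aS,4R,7R,8aR)-7-(tert-butyldimethylsilyloxy)-6,8a-dimethyl-3-(propan-2-yl)-4-(triethylsilyloxy)-1,2,3,3a,4,7,8,8a-octahydroazulen-3-ol | CC[Si](CC)(CC)O[C@@H]1C=C(C)[C@H](O[Si](C)(C)C(C)(C)C)C[C@@]2(C)CC[C@@](O)(C(C)C)[C@H]12
F10 | step 10 | (3R,3aS,4R,7R,8aR)-7-(tert-butyldimethylsilyloxy)-6,8a-dimethyl-3-(propan-2-yl)-1,2,3,3a,4,7,8,8a-octahydroazulene-3,4-diol | O[C@@H]1C=C(C)[C@H](O[Si](C)(C)C(C)(C)C)C[C@@]2(C)CC[C@@](O)(C(C)C)[C@H]12
F11 | step 12 | (1R,2S,3R)-3-[(2R)-2-(tert-butyldimethylsilyloxy)-3-methylbut-3-en-1-yl]-2-[(1S,2E)-1-hydroxybut-2-en-1-yl]-3-methyl-1-(propan-2-yl)cyclopentan-1-ol | C/C=C/[C@H](O)[C@H]1[C@](O)(C(C)C)CC[C@]1(C)C[C@@H](O[Si](C)(C)C(C)(C)C)C(C)=C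
F12 | step 11 | (3aS,4S,7R,8aR)-7-(tert-butyldimethylsilyloxy)-6,8a-dimethyl-4-(triethylsilyloxy)-2,3a,4,7,8,8a-hexahydroazulen-3(1H)-one | CC[Si](CC)(CC)O[C@H]1C=C(C)[C@H](O[Si](C)(C)C(C)(C)C)C[C@@]2(C)CCC(=O)[C@H]12
F13 | step 11 | (3S,3aS,4S,7R,8aR)-7-(tert-butyldimethylsilyloxy)-6,8a-dimethyl-3-(prop-1-en-2-yl)-4-(triethylsilyloxy)-1,2,3,3a,4,7,8,8a-octahydroazulen-3-ol | CC[Si](CC)(CC)O[C@H]1C=C(C)[C@H](O[Si](C)(C)C(C)(C)C)C[C@@]2(C)CC[C@@](O)(C(C)=C)[C@H]12
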